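## Analysis of the target

Unprimed locants (O1, C2, C3, C3a–C7a) denote the dihydrobenzofuran that carries the styryl group (furan ring 1, benzo ring B). Primed locants denote the second dihydrobenzofuran (furan ring 2, benzo ring C). The two bicycles are joined by the C3–C5' bond. Ring B bears the (E)-4-hydroxystyryl group at C4 and a hydroxyl at C6, ring C a hydroxyl at C7'. C2 and C2' each carry a 4-hydroxyphenyl group and C3' a 3,5-dihydroxyphenyl group.

There are four stereocentres, C2 (S), C3 (S), C2' (R) and C3' (R). Each furan ring is 2,3-trans, and the two pairs are of opposite absolute sense. They are separated by ring C and cannot steer each other, so the sense must be imposed twice and independently.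

The sensitive groups are:
- seven phenols, which are prone to oxidation;
- the E-stilbene, which isomerises in light and, being ortho to C3, captures any cation formed at C3;
- the benzylic aryl ether bonds C2–O1 and C2'–O1', which ionise in strong acid and open by β-elimination from a carbanion at C3 or C3'.

The synthesis is hard because C3 is a crowded triaryl-type methine next to the styryl group, and because of the way the resorcinol ring is attached at C3'. That ring is bonded through the carbon meta to both hydroxyls, the one position of a resorcinol that no electrophilic arylation from C3' can reach. It is, however, exactly where the aldol cyclisation of a 1,3,5-triketone places its substituent, so the ring is grown on C3' from an acyl group.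

## Retrosynthetic reasoning

**34 from 33.** All seven phenols are carried as methyl ethers, which survive organolithium, carbene, ylide and base chemistry; only the seven O–CH3 bonds are cut at the end.

**33 from 30 and 26 (O1–C2 and C2–C3).** Both bonds to C2 are cut at once. C2 with its anisyl group is returned as sulfonium ylide 31 (from salt 26); the rest becomes ortho-quinone methide 32, released from 30. This spot is chosen because the trans ring arises in the closure itself, and because the sense at C2/C3 has to come from a reagent: the sulfide in 26 is chiral. The styryl group is already in place, so the methide must be made under base, never through a cation.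

**30 from 18 and 23 (C3–C5').** The forward reaction is addition of aryllithium 27 (from bromide 18) to aldehyde 23. A chlorine at C5' would first have to be turned into an aldehyde and then meet a ring B nucleophile whose ortho oxygen is a methyl ether, which cannot give a quinone methide. A bromine at C5' and reversed polarity avoid both problems. The carbonate on the phenol oxygen of 23 migrates to the new alkoxide, so the leaving group for 32 is installed by the coupling itself.

**23 from 22, 21 and 19.** The C3a–CHO bond is made by formylation of 19 at the position between the styryl carbon and a methoxy group, the most activated open site. Chelation-guided cleavage of the methyl ether next to the aldehyde then uncovers the future O1.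

**26 from 25 and 2; 25 from 24.** The sulfonium salt is cut at the S–benzyl bond, and the bridged sulfide comes in one step from terpene 24.

**18 from 17, and 17 from 15 (key disconnection).** After removal of two O-methyl groups, one ring bond of the resorcinol is cut, between the carbon bearing C3' and its ortho neighbour. All six ring carbons then map onto the hexanetrione chain of 15, with C3' on chain carbon 1. Nothing else works here: a resorcinol is not nucleophilic at the meta carbon, and coupling at a secondary benzylic carbon with a β-oxygen invites elimination. The gain is that C3' carries a carbonyl group through the whole early sequence, which is what the ring-forming step delivers and what lets C3' settle trans.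

**15 from 14, and 14 from 11 and 12.** The chain is cut between C1 and C2. Five of the six carbons come from 12, used as its dianion 13, and the sixth is the aldehyde carbon of 11. Oxidation of carbinol 14 gives 15.

**11 from 10, 9 and 8 (C2'–C3').** The furan ring 2 is opened at C2'–C3'. Forward, a metal carbene at the future C3' inserts into the benzylic C–H bond of the 4-methoxybenzyl ether. This sets C2' under catalyst control, with its aryl group already attached. The cis ester 9 is then epimerised at C3' to 10 and reduced to 11.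

**8 from 7, 6, 5, 3, 1 and 2.** Diazo transfer to aryl acetate 7, one-carbon homologation of aldehyde 3 through nitrile 5, and O-benzylation of 1 with 2 complete the analysis. The bromine of 1, para to the phenol, is the future C5' handle, and its methoxy group is the future 7'-hydroxyl.

## Alternatives that were turned down

**Alternative 1:** Ring B and furan ring 1 are taken apart together into three alkynes. Forward, RhCl(PPh3)3 would join the ynol ether and the enyne alkyne of tethered diyne A2 with ethoxyacetylene A3, forming C3a–C7a, C4–C5 and C6–C7 and giving A1.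
- For: the benzo ring appears with its styryl and oxygen substituents in one step, and no quinone methide ever sits next to the styryl group. On that point it is stronger than the chosen route.
- Against: A2 needs C2 and C3 set in an open chain beside ring 2. It contains an ethynyl ether of a secondary benzylic alcohol and a propargylic, doubly benzylic C3–H, both fragile. Only a weak electronic bias decides whether the ethoxy group of A3 ends at C6 or C5. The meta-linked resorcinol on C3' is not addressed at all.
- Comparison: the chosen route buys ring B ready-made in 19 and fixes every regiochemical question by known aromatic substitution. A2 would cost at least as many steps.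

**Alternative 2:** Furan ring 2 is traced back to a six-membered lactone. Forward, aqueous NaOH opens trans-3-bromo-dihydrocoumarin A5 and the phenoxide displaces bromide, forming O1'–C2' and giving acid A4.
- For: the C3' aryl group would come from conjugate arylation of a coumarin with a bought arylboron reagent. The meta-linked ring is purchased, not built, and C3' is set by a dependable catalytic method. This is shorter and stronger than the chosen route on that point.
- Against: C2' ends as a carboxylic acid. Its 4-hydroxyphenyl group must then be installed by decarboxylative arylation at an oxygen-bearing sp3 carbon, where only substrate bias gives trans. The α-bromo acid can also lose HBr under the hydroxide conditions.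
- Comparison: the chosen route sets C2' with its aryl group in the same catalyst-controlled step that closes ring 2, and needs no C(sp3)–aryl coupling.

**Alternative 3:** Both furan rings are opened at their O–C2 bonds. Forward, HCl in methanol removes the three methoxymethyl groups of bis-carbinol A7 and ionises both benzylic carbinols; the ring B and ring C phenols capture the cations, forming O1–C2 and O1'–C2' and giving A6.
- For: two rings form in one step, the carbinol centres need no control, and trans follows from C3 and C3'. In rings per step it is stronger than the chosen route.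
- Against: C3 and C3' would have to be set absolutely in an open chain, for which no dependable method exists. The C2 cation also lies beside the styryl group and two electron-rich rings, so Prins and Friedel–Crafts closures compete.
- Comparison: the chosen route never forms a benzylic cation in the presence of the stilbene and sets each stereocentre pair with a chiral reagent.

Key step: step 11

Assumption: the sense of induction of Rh2(S-PTTL)4 in step 6 (C2' = R) and of salt 26 in step 19 (C2 = S) is assigned by analogy with related benzylic insertions and ylide transfers; if either is opposite, the mirror-image catalyst or the sulfide from (S)-limonene is used with no other change.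

## Route

Step 1
Reactants: 1 5-bromo-2-hydroxy-3-methoxybenzaldehyde; 2 4-methoxybenzyl chloride
Product: 3 5-bromo-3-methoxy-2-[(4-methoxyphenyl)methoxy]benzaldehyde
Conditions: K2CO3, KI (cat.), DMF, 60 °C
Reagents that add atoms: none
Why: Williamson ether synthesis; the phenoxide of 1 displaces chloride from the activated benzylic halide, with iodide catalysis.

Step 2
Reactants: 3 5-bromo-3-methoxy-2-[(4-methoxyphenyl)methoxy]benzaldehyde
Product: 5 2-{5-bromo-3-methoxy-2-[(4-methoxyphenyl)methoxy]phenyl}acetonitrile, via N-formyl enamide sulfone 4 (not isolated)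
Conditions: TosMIC, t-BuOK, DME, −40 °C; then MeOH, reflux
Reagents that add atoms: tosylmethyl isocyanide (TosMIC), Cc1ccc(cc1)S(=O)(=O)C[N+]#[C-]
Why: van Leusen reductive cyanation; the TosMIC anion adds to the aldehyde and the oxazoline opens to 4, then methanol removes the formyl group and sulfinate leaves, giving the homologous nitrile. The low temperature of the first stage should suppress oxazole formation.

Step 3
Reactants: 5 2-{5-bromo-3-methoxy-2-[(4-methoxyphenyl)methoxy]phenyl}acetonitrile
Product: 6 2-{5-bromo-3-methoxy-2-[(4-methoxyphenyl)methoxy]phenyl}acetic acid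
Conditions: KOH, EtOH/H2O, reflux; then 1 M HCl, 0 °C
Reagents that add atoms: water, O; potassium hydroxide, [K+].[OH-]
Why: Base hydrolysis of an unhindered arylacetonitrile through the amide; the aryl bromide and both ethers are inert to hydroxide, and brief cold acidification spares the benzyl ether.

Step 4
Reactants: 6 2-{5-bromo-3-methoxy-2-[(4-methoxyphenyl)methoxy]phenyl}acetic acid
Product: 7 methyl 2-{5-bromo-3-methoxy-2-[(4-methoxyphenyl)methoxy]phenyl}acetate
Conditions: MeI, K2CO3, DMF, rt
Reagents that add atoms: iodomethane, CI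
Why: SN2 O-alkylation of the carboxylate.

Step 5
Reactants: 7 methyl 2-{5-bromo-3-methoxy-2-[(4-methoxyphenyl)methoxy]phenyl}acetate
Product: 8 methyl 2-{5-bromo-3-methoxy-2-[(4-methoxyphenyl)methoxy]phenyl}-2-diazoacetate
Conditions: p-ABSA, DBU, MeCN, 0 °C → rt
Reagents that add atoms: 4-acetamidobenzenesulfonyl azide (p-ABSA), CC(=O)Nc1ccc(cc1)S(=O)(=O)N=[N+]=[N-]
Why: Regitz diazo transfer to the aryl acetate enolate, the standard entry to aryldiazoacetates.

Step 6
Reactants: 8 methyl 2-{5-bromo-3-methoxy-2-[(4-methoxyphenyl)methoxy]phenyl}-2-diazoacetate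
Product: 9 methyl (2R,3S)-5-bromo-7-methoxy-2-(4-methoxyphenyl)-2,3-dihydro-1-benzofuran-3-carboxylate (cis)
Conditions: Rh2(S-PTTL)4 (dirhodium tetrakis[N-phthaloyl-(S)-tert-leucinate], 1 mol %), toluene, −60 °C
Reagents that add atoms: none
Why: Intramolecular 1,5 C–H insertion of the donor/acceptor rhodium carbene into the benzylic C–H bond of the ether, which is activated by oxygen and by the anisyl ring; the concerted insertion closes the five-membered ring cis. The chiral carboxylate ligands select one of the two enantiotopic benzylic hydrogens and so set C2' as R.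

Step 7
Reactants: 9 methyl (2R,3S)-5-bromo-7-methoxy-2-(4-methoxyphenyl)-2,3-dihydro-1-benzofuran-3-carboxylate
Product: 10 methyl (2R,3R)-5-bromo-7-methoxy-2-(4-methoxyphenyl)-2,3-dihydro-1-benzofuran-3-carboxylate (trans)
Conditions: NaOMe (0.3 equiv), MeOH, 0 °C → rt
Reagents that add atoms: none
Why: Thermodynamic epimerisation through the ester enolate; only C3' is acidic and the 2,3-trans ester is favoured, while C2' is untouched. Sub-stoichiometric base and low temperature are chosen to keep E1cB opening of C2'–O1' slow.

Step 8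
Reactants: 10 methyl (2R,3R)-5-bromo-7-methoxy-2-(4-methoxyphenyl)-2,3-dihydro-1-benzofuran-3-carboxylate
Product: 11 (2R,3R)-5-bromo-7-methoxy-2-(4-methoxyphenyl)-2,3-dihydro-1-benzofuran-3-carbaldehyde
Conditions: i-Bu2AlH (DIBAL-H, 1.1 equiv), CH2Cl2, −78 °C; then MeOH, aq. KNaC4H4O6
Reagents that add atoms: none
Why: Partial reduction of the ester; the aluminium hemiacetal is stable at −78 °C and collapses to the aldehyde only on work-up. The aldehyde is used crude at once.

Step 9
Reactants: 11 (2R,3R)-5-bromo-7-methoxy-2-(4-methoxyphenyl)-2,3-dihydro-1-benzofuran-3-carbaldehyde; 12 acetylacetone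
Product: 14 6-[(2R,3S)-5-bromo-7-methoxy-2-(4-methoxyphenyl)-2,3-dihydro-1-benzofuran-3-yl]-6-hydroxyhexane-2,4-dione (both carbinol epimers), via acetylacetone dianion 13 (not isolated)
Conditions: 12, LDA (LiN(i-Pr)2, 2.1 equiv), THF, −78 → 0 °C; then 11, −78 °C; aq. NH4Cl
Reagents that add atoms: none
Why: Aldol addition of a β-diketone 1,3-dianion through its terminal, more basic carbon; at −78 °C carbonyl addition should outrun proton transfer from the α-aryl position. The new carbinol centre is removed in step 10.

Step 10
Reactants: 14 6-[(2R,3S)-5-bromo-7-methoxy-2-(4-methoxyphenyl)-2,3-dihydro-1-benzofuran-3-yl]-6-hydroxyhexane-2,4-dione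
Product: 15 1-[(2R,3R)-5-bromo-7-methoxy-2-(4-methoxyphenyl)-2,3-dihydro-1-benzofuran-3-yl]hexane-1,3,5-trione
Conditions: Dess–Martin periodinane, NaHCO3, CH2Cl2, 0 °C → rt
Reagents that add atoms: none
Why: Dess–Martin oxidation of the secondary alcohol under buffered, neutral conditions; the enolised β-diketone is inert and C3' meets no base.

Step 11
Reactants: 15 1-[(2R,3R)-5-bromo-7-methoxy-2-(4-methoxyphenyl)-2,3-dihydro-1-benzofuran-3-yl]hexane-1,3,5-trione
Product: 17 5-[(2R,3R)-5-bromo-7-methoxy-2-(4-methoxyphenyl)-2,3-dihydro-1-benzofuran-3-yl]benzene-1,3-diol, via cyclic aldol 16 (not isolated)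
Conditions: K2CO3, MeOH, 0 °C → rt; then HCl/MeOH (to pH 2), rt
Reagents that add atoms: none
Why: Carbonate deprotonates the triketone between its carbonyl groups, and through the small equilibrium share of the extended enolate of the C3/C5 diketone the terminal methyl carbon C6 adds to the C1 ketone, the only carbonyl not held in that enolate. This 6-(enolendo)-exo-trig aldol closes the one new ring as 16; acidification then removes water and the two remaining carbonyls enolise, so the ring becomes the 3,5-dihydroxyphenyl ring with C3' on the carbon meta to both hydroxyls. The closest known reaction is the aldol cyclisation and aromatisation of 1,3,5-triketones to 5-substituted resorcinols, as in orcinol from heptane-2,4,6-trione. No new stereogenic atom is made; C3' is the one centre free to move, and while C1 is a carbonyl it can only settle in the more stable trans arrangement against the fixed anisyl group on C2'. After aromatisation C3' is locked and from then on holds C2' in place, because any later ionisation at C2' recloses trans to it. The step needs C6-to-C1 closure to win over attack of C3' on the C5 carbonyl; that spiro aldol cannot aromatise and is reversible. It also needs to win over O-closure to a 4-pyranone, which is acid-promoted, so acid is added only after the C–C bond exists, and over retro-Claisen cleavage, which the mild base and low temperature disfavour. Loss of O1' from a C3' enolate is unlikely, because C3'–H is the least acidic α-hydrogen of the enolised triketone and the C2'–O1' bond lies near the nodal plane of such an enolate in the five-membered ring.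

Step 12
Reactants: 17 5-[(2R,3R)-5-bromo-7-methoxy-2-(4-methoxyphenyl)-2,3-dihydro-1-benzofuran-3-yl]benzene-1,3-diol
Product: 18 (2R,3R)-5-bromo-3-(3,5-dimethoxyphenyl)-7-methoxy-2-(4-methoxyphenyl)-2,3-dihydro-1-benzofuran
Conditions: MeI, K2CO3, acetone, reflux
Reagents that add atoms: iodomethane, CI
Why: Williamson O-methylation of both phenols, which removes the acidic hydrogens before the organolithium step.

Step 13
Reactants: 19 resveratrol trimethyl ether, (E)-1,3-dimethoxy-5-[2-(4-methoxyphenyl)ethenyl]benzene
Product: 21 2,4-dimethoxy-6-[(E)-2-(4-methoxyphenyl)ethenyl]benzaldehyde, via iminium salt 20 (not isolated)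
Conditions: POCl3, DMF, 0 °C → rt; then aq. NaOAc
Reagents that add atoms: N,N-dimethylformamide, CN(C)C=O; water, O
Why: Vilsmeier–Haack formylation at the ring carbon ortho to one methoxy group and para to the other, the most nucleophilic open site; the carbon between the two methoxy groups is more crowded and the alkene is less electron-rich than the dimethoxyarene.

Step 14
Reactants: 21 2,4-dimethoxy-6-[(E)-2-(4-methoxyphenyl)ethenyl]benzaldehyde
Product: 22 2-hydroxy-4-methoxy-6-[(E)-2-(4-methoxyphenyl)ethenyl]benzaldehyde
Conditions: BCl3 (1.2 equiv), CH2Cl2, −78 → 0 °C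
Reagents that add atoms: none
Why: Chelation-controlled demethylation; boron binds between the aldehyde oxygen and the ortho methoxy group and chloride cleaves only that O–CH3 bond, leaving the two unchelated methyl ethers.

Step 15
Reactants: 22 2-hydroxy-4-methoxy-6-[(E)-2-(4-methoxyphenyl)ethenyl]benzaldehyde
Product: 23 tert-butyl 2-formyl-5-methoxy-3-[(E)-2-(4-methoxyphenyl)ethenyl]phenyl carbonate
Conditions: Boc2O, i-Pr2NEt, DMAP (cat.), CH2Cl2, 0 °C → rt
Reagents that add atoms: di-tert-butyl dicarbonate, CC(C)(C)OC(=O)OC(=O)OC(C)(C)C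
Why: DMAP-catalysed acylation of the phenol; the aryl carbonate is the migrating group needed in step 18.

Step 16
Reactants: 24 (R)-limonene
Product: 25 (1R,4R,5R)-4,7,7-trimethyl-6-thiabicyclo[3.2.1]octane (isothiocineole)
Conditions: S8, γ-terpinene, neat, 110 °C
Reagents that add atoms: sulfur, S1SSSSSSS1
Why: Known radical addition of sulfur across the ring alkene and the isopropenyl group of limonene with γ-terpinene as hydrogen donor; the limonene stereocentre is kept and the bridge fixes the second ring-fusion carbon.

Step 17
Reactants: 25 (1R,4R,5R)-4,7,7-trimethyl-6-thiabicyclo[3.2.1]octane; 2 4-methoxybenzyl chloride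
Product: 26 (1R,4R,5R,6R)-6-[(4-methoxyphenyl)methyl]-4,7,7-trimethyl-6-thiabicyclo[3.2.1]octan-6-ium tetrafluoroborate (benzyl group exo on sulfur)
Conditions: AgBF4, CH2Cl2, 0 °C → rt
Reagents that add atoms: silver tetrafluoroborate, [Ag+].F[B-](F)(F)F
Why: S-alkylation of the sulfide with silver-assisted loss of chloride; attack through the less hindered exo lone pair should give one sulfonium diastereomer with a non-nucleophilic counter-ion.

Step 18
Reactants: 18 (2R,3R)-5-bromo-3-(3,5-dimethoxyphenyl)-7-methoxy-2-(4-methoxyphenyl)-2,3-dihydro-1-benzofuran; 23 tert-butyl 2-formyl-5-methoxy-3-[(E)-2-(4-methoxyphenyl)ethenyl]phenyl carbonate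
Product: 30 tert-butyl {2-[tert-butyl(dimethyl)silyl]oxy-4-methoxy-6-[(E)-2-(4-methoxyphenyl)ethenyl]phenyl}[(2R,3R)-3-(3,5-dimethoxyphenyl)-7-methoxy-2-(4-methoxyphenyl)-2,3-dihydro-1-benzofuran-5-yl]methyl carbonate (both carbinol epimers), via aryllithium 27 (not isolated), via lithium alkoxide 28 (not isolated), via lithium phenoxide 29 (not isolated)
Conditions: n-BuLi, THF, −78 °C; 23, −78 °C; then TBSCl, DMPU, −78 → 0 °C
Reagents that add atoms: tert-butyldimethylsilyl chloride, CC(C)(C)[Si](C)(C)Cl
Why: Bromine–lithium exchange and addition of 27 to the aldehyde form the C3–C5' bond; alkoxide 28 takes the carbonate from the neighbouring phenol oxygen through a six-membered transition state, and the lithium phenoxide 29, persistent in the cold, is capped by silylation. The leaving group for the quinone methide is thus installed without acid, which matters because the ortho styryl group would capture a benzylic cation; the carbinol centre is not controlled and is erased in step 19.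

Step 19
Reactants: 30 tert-butyl {2-[tert-butyl(dimethyl)silyl]oxy-4-methoxy-6-[(E)-2-(4-methoxyphenyl)ethenyl]phenyl}[(2R,3R)-3-(3,5-dimethoxyphenyl)-7-methoxy-2-(4-methoxyphenyl)-2,3-dihydro-1-benzofuran-5-yl]methyl carbonate; 26 (1R,4R,5R,6R)-6-[(4-methoxyphenyl)methyl]-4,7,7-trimethyl-6-thiabicyclo[3.2.1]octan-6-ium tetrafluoroborate
Product: 33 (2S,3S)-3-[(2R,3R)-3-(3,5-dimethoxyphenyl)-7-methoxy-2-(4-methoxyphenyl)-2,3-dihydro-1-benzofuran-5-yl]-6-methoxy-2-(4-methoxyphenyl)-4-[(E)-2-(4-methoxyphenyl)ethenyl]-2,3-dihydro-1-benzofuran, via sulfonium ylide 31 (not isolated), via ortho-quinone methide 32 (not isolated)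
Conditions: 26 (1.5 equiv), CsF, Cs2CO3, MeCN, 0 °C → rt, slow addition of 30
Reagents that add atoms: none
Why: Formal [4+1] annulation of an ortho-quinone methide with a sulfonium ylide; fluoride removes the silyl group and the phenoxide expels tert-butyl carbonate to give 32, ylide 31 adds to the methide carbon (C3), and the phenoxide displaces the sulfide in a 5-exo-tet SN2 closure that forms O1–C2. The chiral sulfide fixes the reacting face of the ylide carbon and hence C2 (S after inversion); C3 follows as trans because closure of the anti betaine is the easier one. The distant C2' and C3' have no say, so this is reagent control.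

Step 20
Reactants: 33 (2S,3S)-3-[(2R,3R)-3-(3,5-dimethoxyphenyl)-7-methoxy-2-(4-methoxyphenyl)-2,3-dihydro-1-benzofuran-5-yl]-6-methoxy-2-(4-methoxyphenyl)-4-[(E)-2-(4-methoxyphenyl)ethenyl]-2,3-dihydro-1-benzofuran
Product: 34 5-[(2R,3R)-7-hydroxy-5-{(2S,3S)-6-hydroxy-2-(4-hydroxyphenyl)-4-[(E)-2-(4-hydroxyphenyl)ethenyl]-2,3-dihydro-1-benzofuran-3-yl}-2-(4-hydroxyphenyl)-2,3-dihydro-1-benzofuran-3-yl]benzene-1,3-diol (CNP0172909.1)
Conditions: BBr3 (excess), CH2Cl2, −78 °C → rt; MeOH quench, dark
Reagents that add atoms: none
Why: Global aryl methyl ether cleavage; boron binds each ether oxygen and bromide attacks the methyl carbon, so the aryl–O bonds stay, and both furan rings are already in their stable trans form.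

## Compound list

1 | 5-bromo-2-hydroxy-3-methoxybenzaldehyde | COc1cc(Br)cc(C=O)c1O | starting material
2 | 4-methoxybenzyl chloride | COc1ccc(CCl)cc1 | starting material
3 | 5-bromo-3-methoxy-2-[(4-methoxyphenyl)methoxy]benzaldehyde | COc1ccc(COc2c(OC)cc(Br)cc2C=O)cc1 | intermediate
4 | N-[2-{5-bromo-3-methoxy-2-[(4-methoxyphenyl)methoxy]phenyl}-1-(4-methylbenzenesulfonyl)ethenyl]formamide | COc1ccc(COc2c(OC)cc(Br)cc2C=C(NC=O)S(=O)(=O)c2ccc(C)cc2)cc1 | intermediate (not isolated)
5 | 2-{5-bromo-3-methoxy-2-[(4-methoxyphenyl)methoxy]phenyl}acetonitrile | COc1ccc(COc2c(OC)cc(Br)cc2CC#N)cc1 | intermediate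
6 | 2-{5-bromo-3-methoxy-2-[(4-methoxyphenyl)methoxy]phenyl}acetic acid | COc1ccc(COc2c(OC)cc(Br)cc2CC(=O)O)cc1 | intermediate
7 | methyl 2-{5-bromo-3-methoxy-2-[(4-methoxyphenyl)methoxy]phenyl}acetate | COc1ccc(COc2c(OC)cc(Br)cc2CC(=O)OC)cc1 | intermediate
8 | methyl 2-{5-bromo-3-methoxy-2-[(4-methoxyphenyl)methoxy]phenyl}-2-diazoacetate | COc1ccc(COc2c(OC)cc(Br)cc2C(=[N+]=[N-])C(=O)OC)cc1 | intermediate
9 | methyl (2R,3S)-5-bromo-7-methoxy-2-(4-methoxyphenyl)-2,3-dihydro-1-benzofuran-3-carboxylate | Brc1cc(OC)c2c(c1)[C@H](C(=O)OC)[C@H](c1ccc(OC)cc1)O2 | intermediate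
10 | methyl (2R,3R)-5-bromo-7-methoxy-2-(4-methoxyphenyl)-2,3-dihydro-1-benzofuran-3-carboxylate | Brc1cc(OC)c2c(c1)[C@@H](C(=O)OC)[C@H](c1ccc(OC)cc1)O2 | intermediate
11 | (2R,3R)-5-bromo-7-methoxy-2-(4-methoxyphenyl)-2,3-dihydro-1-benzofuran-3-carbaldehyde | Brc1cc(OC)c2c(c1)[C@@H](C=O)[C@H](c1ccc(OC)cc1)O2 | intermediate
12 | acetylacetone (pentane-2,4-dione) | CC(=O)CC(C)=O | starting material
13 | dilithium salt of the acetylacetone 1,3-dianion | [Li+].[Li+].[CH2-]C(=O)[CH-]C(C)=O | intermediate (not isolated)
14 | 6-[(2R,3S)-5-bromo-7-methoxy-2-(4-methoxyphenyl)-2,3-dihydro-1-benzofuran-3-yl]-6-hydroxyhexane-2,4-dione, both carbinol epimers | Brc1cc(OC)c2c(c1)[C@@H](C(O)CC(=O)CC(C)=O)[C@H](c1ccc(OC)cc1)O2 | intermediate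
15 | 1-[(2R,3R)-5-bromo-7-methoxy-2-(4-methoxyphenyl)-2,3-dihydro-1-benzofuran-3-yl]hexane-1,3,5-trione | Brc1cc(OC)c2c(c1)[C@@H](C(=O)CC(=O)CC(C)=O)[C@H](c1ccc(OC)cc1)O2 | intermediate (key-step precursor)
16 | 5-[(2R,3R)-5-bromo-7-methoxy-2-(4-methoxyphenyl)-2,3-dihydro-1-benzofuran-3-yl]-5-hydroxycyclohexane-1,3-dione | Brc1cc(OC)c2c(c1)[C@@H](C1(O)CC(=O)CC(=O)C1)[C@H](c1ccc(OC)cc1)O2 | intermediate (not isolated)
17 | 5-[(2R,3R)-5-bromo-7-methoxy-2-(4-methoxyphenyl)-2,3-dihydro-1-benzofuran-3-yl]benzene-1,3-diol | Brc1cc(OC)c2c(c1)[C@@H](c1cc(O)cc(O)c1)[C@H](c1ccc(OC)cc1)O2 | intermediate (key-step product)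
18 | (2R,3R)-5-bromo-3-(3,5-dimethoxyphenyl)-7-methoxy-2-(4-methoxyphenyl)-2,3-dihydro-1-benzofuran | Brc1cc(OC)c2c(c1)[C@@H](c1cc(OC)cc(OC)c1)[C@H](c1ccc(OC)cc1)O2 | intermediate
19 | resveratrol trimethyl ether | COc1ccc(/C=C/c2cc(OC)cc(OC)c2)cc1 | starting material
20 | {2,4-dimethoxy-6-[(E)-2-(4-methoxyphenyl)ethenyl]phenyl}methylidene(dimethyl)iminium dichlorophosphate | COc1ccc(/C=C/c2cc(OC)cc(OC)c2C=[N+](C)C)cc1.[O-]P(Cl)(Cl)=O | intermediate (not isolated)
21 | 2,4-dimethoxy-6-[(E)-2-(4-methoxyphenyl)ethenyl]benzaldehyde | COc1ccc(/C=C/c2cc(OC)cc(OC)c2C=O)cc1 | intermediate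
22 | 2-hydroxy-4-methoxy-6-[(E)-2-(4-methoxyphenyl)ethenyl]benzaldehyde | COc1ccc(/C=C/c2cc(OC)cc(O)c2C=O)cc1 | intermediate
23 | tert-butyl 2-formyl-5-methoxy-3-[(E)-2-(4-methoxyphenyl)ethenyl]phenyl carbonate | COc1ccc(/C=C/c2cc(OC)cc(OC(=O)OC(C)(C)C)c2C=O)cc1 | intermediate
24 | (R)-limonene | CC1=CC[C@@H](CC1)C(C)=C | starting material
25 | (1R,4R,5R)-4,7,7-trimethyl-6-thiabicyclo[3.2.1]octane | C[C@@H]1CC[C@@H]2C[C@H]1SC2(C)C | intermediate
26 | (1R,4R,5R,6R)-6-[(4-methoxyphenyl)methyl]-4,7,7-trimethyl-6-thiabicyclo[3.2.1]octan-6-ium tetrafluoroborate | C[C@@H]1CC[C@@H]2C[C@H]1[S@@+](Cc1ccc(OC)cc1)C2(C)C.F[B-](F)(F)F | intermediate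
27 | [(2R,3R)-3-(3,5-dimethoxyphenyl)-7-methoxy-2-(4-methoxyphenyl)-2,3-dihydro-1-benzofuran-5-yl]lithium | [Li]c1cc(OC)c2c(c1)[C@@H](c1cc(OC)cc(OC)c1)[C@H](c1ccc(OC)cc1)O2 | intermediate (not isolated)
28 | lithium alkoxide of the aldehyde adduct, carbonate still on the phenol oxygen, both carbinol epimers | COc1ccc(/C=C/c2cc(OC)cc(OC(=O)OC(C)(C)C)c2C(O[Li])c2cc(OC)c3c(c2)[C@@H](c2cc(OC)cc(OC)c2)[C@H](c2ccc(OC)cc2)O3)cc1 | intermediate (not isolated)
29 | lithium phenoxide after carbonate migration to the benzylic oxygen, both carbinol epimers | COc1ccc(/C=C/c2cc(OC)cc(O[Li])c2C(OC(=O)OC(C)(C)C)c2cc(OC)c3c(c2)[C@@H](c2cc(OC)cc(OC)c2)[C@H](c2ccc(OC)cc2)O3)cc1 | intermediate (not isolated)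
30 | tert-butyl {2-[tert-butyl(dimethyl)silyl]oxy-4-methoxy-6-[(E)-2-(4-methoxyphenyl)ethenyl]phenyl}[(2R,3R)-3-(3,5-dimethoxyphenyl)-7-methoxy-2-(4-methoxyphenyl)-2,3-dihydro-1-benzofuran-5-yl]methyl carbonate, both carbinol epimers | COc1ccc(/C=C/c2cc(OC)cc(O[Si](C)(C)C(C)(C)C)c2C(OC(=O)OC(C)(C)C)c2cc(OC)c3c(c2)[C@@H](c2cc(OC)cc(OC)c2)[C@H](c2ccc(OC)cc2)O3)cc1 | intermediate
31 | (4-methoxyphenyl)methylide of sulfonium salt 26 | C[C@@H]1CC[C@@H]2C[C@H]1[S@@+]([CH-]c1ccc(OC)cc1)C2(C)C | intermediate (not isolated)
32 | 6-{[(2R,3R)-3-(3,5-dimethoxyphenyl)-7-methoxy-2-(4-methoxyphenyl)-2,3-dihydro-1-benzofuran-5-yl]methylidene}-3-methoxy-5-[(E)-2-(4-methoxyphenyl)ethenyl]cyclohexa-2,4-dien-1-one | O=C1C=C(OC)C=C(/C=C/c2ccc(OC)cc2)C1=Cc1cc(OC)c2c(c1)[C@@H](c1cc(OC)cc(OC)c1)[C@H](c1ccc(OC)cc1)O2 | intermediate (not isolated)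
33 | (2S,3S)-3-[(2R,3R)-3-(3,5-dimethoxyphenyl)-7-methoxy-2-(4-methoxyphenyl)-2,3-dihydro-1-benzofuran-5-yl]-6-methoxy-2-(4-methoxyphenyl)-4-[(E)-2-(4-methoxyphenyl)ethenyl]-2,3-dihydro-1-benzofuran | COc1ccc(/C=C/c2cc(OC)cc3c2[C@H](c2cc(OC)c4c(c2)[C@@H](c2cc(OC)cc(OC)c2)[C@H](c2ccc(OC)cc2)O4)[C@@H](c2ccc(OC)cc2)O3)cc1 | intermediate
34 | 5-[(2R,3R)-7-hydroxy-5-{(2S,3S)-6-hydroxy-2-(4-hydroxyphenyl)-4-[(E)-2-(4-hydroxyphenyl)ethenyl]-2,3-dihydro-1-benzofuran-3-yl}-2-(4-hydroxyphenyl)-2,3-dihydro-1-benzofuran-3-yl]benzene-1,3-diol | Oc1ccc(/C=C/c2cc(O)cc3c2[C@H](c2cc(O)c4c(c2)[C@@H](c2cc(O)cc(O)c2)[C@H](c2ccc(O)cc2)O4)[C@@H](c2ccc(O)cc2)O3)cc1 | target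

## Step count and least certain steps

Total step count: 20. Longest linear sequence: 15 steps (steps 1 to 12, then 18, 19 and 20).

**Step 11 (key step).** The most likely failure is closure through the wrong manifold: oxygen attack giving a 4-pyranone, or retro-Claisen loss of acyl units, because the C1 ketone is hindered and the carbon closure is slow. Long exposure to base could also open the furan ring by loss of O1' and erode the configuration at C2'. The fallback attaches the arene instead of growing it and sets out from 3. Addition of 3,5-dimethoxyphenylmagnesium bromide would give (3,5-dimethoxyphenyl){5-bromo-3-methoxy-2-[(4-methoxyphenyl)methoxy]phenyl}methanol F1, and MnO2 oxidation the diaryl ketone F2. Hydrazine would then give the hydrazone F3, which MnO2 oxidises to the diaryldiazomethane F4. Rh2(S-PTAD)4 (dirhodium tetrakis[(S)-(1-adamantyl)(N-phthalimido)acetate]) or its mirror image, chosen for 3'R, should insert the donor/donor carbene into the benzylic C–H bond and give the cis diaryl dihydrobenzofuran F5. Trifluoroacetic acid would then equilibrate C2' to trans, and the route is rejoined at 18.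

**Step 19.** Facial selection by the chiral ylide on a crowded quinone methide may be incomplete, giving both trans diastereomers. The methide may also be lost to dimerisation or to attack by the neighbouring styryl group before the ylide reaches it. The fallback gives up reagent control: from 30, the achiral salt 1-[(4-methoxyphenyl)methyl]thiolan-1-ium tetrafluoroborate F6 (from tetrahydrothiophene, 2 and AgBF4) would give 33 together with its (2R,3R,2'R,3'R) diastereomer F7. Because ring 2 is already a single enantiomer, these are diastereomers and would be separated by preparative HPLC, returning to the route at 33.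

**Step 18.** Carbonate may be lost before silylation, or migration may be incomplete. The electron-rich benzylic carbonate may also ionise on silica, with capture by the styryl group. The fallback separates coupling and activation. From 18 and 22, aryllithium 27 would be added to the preformed sodium phenoxide of 22 (NaH) to give the diol 2-{hydroxy[aryl]methyl}-5-methoxy-3-[(E)-2-(4-methoxyphenyl)ethenyl]phenol F8. Acetic anhydride and pyridine would give the diacetate F9. With K2CO3 and a little methanol in MeCN in the presence of 26, F9 should release 32 and rejoin the route at 33.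

**Step 9.** Proton transfer from the α-aryl aldehyde to the dianion may win over addition, giving enolisation, loss of material and possibly ring opening. The fallback replaces the basic nucleophile by a Lewis acid-mediated one. From 12, silylation would give 2,4-bis(trimethylsilyloxy)penta-1,3-diene F10, which with TiCl4 in CH2Cl2 at −78 °C should add through its terminal carbon to 11 in a vinylogous Mukaiyama aldol reaction and return to the route at 14.

**Step 6 (with step 7).** The methoxy group beside the ether oxygen may disturb the conformation the catalyst relies on and lower the enantioselectivity, and step 7 could erode it further by ring opening. The fallback is resolution in place of asymmetric catalysis. From 8, Rh2(OAc)4 would give racemic cis ester, that is 9 with its enantiomer F11. Epimerisation would give 10 with its enantiomer F12, and preparative chromatography on a chiral phase would return pure 10.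

**Step 20.** The Lewis acid may ionise the benzylic C–O bonds, causing ring opening or epimerisation, or start cationic reactions of the stilbene. The fallback changes the mechanism to nucleophilic dealkylation: from 33, NaSEt in DMF at 140 °C would cleave the methyl ethers by thiolate attack under basic conditions and give 34 directly.

## Further compounds

F1 | step 11 | (3,5-dimethoxyphenyl){5-bromo-3-methoxy-2-[(4-methoxyphenyl)methoxy]phenyl}methanol | COc1ccc(COc2c(OC)cc(Br)cc2C(O)c2cc(OC)cc(OC)c2)cc1
F2 | step 11 | (3,5-dimethoxyphenyl){5-bromo-3-methoxy-2-[(4-methoxyphenyl)methoxy]phenyl}methanone | COc1ccc(COc2c(OC)cc(Br)cc2C(=O)c2cc(OC)cc(OC)c2)cc1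
F3 | step 11 | hydrazone of F2 | COc1ccc(COc2c(OC)cc(Br)cc2C(=NN)c2cc(OC)cc(OC)c2)cc1
F4 | step 11 | (3,5-dimethoxyphenyl){5-bromo-3-methoxy-2-[(4-methoxyphenyl)methoxy]phenyl}diazomethane | COc1ccc(COc2c(OC)cc(Br)cc2C(=[N+]=[N-])c2cc(OC)cc(OC)c2)cc1
F5 | step 11 | (2S,3R)-5-bromo-3-(3,5-dimethoxyphenyl)-7-methoxy-2-(4-methoxyphenyl)-2,3-dihydro-1-benzofuran (cis) | Brc1cc(OC)c2c(c1)[C@@H](c1cc(OC)cc(OC)c1)[C@@H](c1ccc(OC)cc1)O2
F6 | step 19 | 1-[(4-methoxyphenyl)methyl]thiolan-1-ium tetrafluoroborate | COc1ccc(C[S+]2CCCC2)cc1.F[B-](F)(F)F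
F7 | step 19 | (2R,3R)-3-[(2R,3R)-3-(3,5-dimethoxyphenyl)-7-methoxy-2-(4-methoxyphenyl)-2,3-dihydro-1-benzofuran-5-yl]-6-methoxy-2-(4-methoxyphenyl)-4-[(E)-2-(4-methoxyphenyl)ethenyl]-2,3-dihydro-1-benzofuran | COc1ccc(/C=C/c2cc(OC)cc3c2[C@@H](c2cc(OC)c4c(c2)[C@@H](c2cc(OC)cc(OC)c2)[C@H](c2ccc(OC)cc2)O4)[C@H](c2ccc(OC)cc2)O3)cc1
F8 | step 18 | 2-{[(2R,3R)-3-(3,5-dimethoxyphenyl)-7-methoxy-2-(4-methoxyphenyl)-2,3-dihydro-1-benzofuran-5-yl](hydroxy)methyl}-5-methoxy-3-[(E)-2-(4-methoxyphenyl)ethenyl]phenol, both carbinol epimers | COc1ccc(/C=C/c2cc(OC)cc(O)c2C(O)c2cc(OC)c3c(c2)[C@@H](c2cc(OC)cc(OC)c2)[C@H](c2ccc(OC)cc2)O3)cc1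
F9 | step 18 | diacetate of F8 | COc1ccc(/C=C/c2cc(OC)cc(OC(C)=O)c2C(OC(C)=O)c2cc(OC)c3c(c2)[C@@H](c2cc(OC)cc(OC)c2)[C@H](c2ccc(OC)cc2)O3)cc1
F10 | step 9 | 2,4-bis(trimethylsilyloxy)penta-1,3-diene | C=C(O[Si](C)(C)C)C=C(C)O[Si](C)(C)C
F11 | step 6 | methyl (2S,3R)-5-bromo-7-methoxy-2-(4-methoxyphenyl)-2,3-dihydro-1-benzofuran-3-carboxylate | Brc1cc(OC)c2c(c1)[C@@H](C(=O)OC)[C@@H](c1ccc(OC)cc1)O2
F12 | step 6 | methyl (2S,3S)-5-bromo-7-methoxy-2-(4-methoxyphenyl)-2,3-dihydro-1-benzofuran-3-carboxylate | Brc1cc(OC)c2c(c1)[C@H](C(=O)OC)[C@@H](c1ccc(OC)cc1)O2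
F0 | step 20 | none | none
A1 | alternative 1 | 6-O-ethyl hexamethyl ether of the target | COc1ccc(/C=C/c2cc(OCC)cc3c2[C@H](c2cc(OC)c4c(c2)[C@@H](c2cc(OC)cc(OC)c2)[C@H](c2ccc(OC)cc2)O4)[C@@H](c2ccc(OC)cc2)O3)cc1
A2 | alternative 1 | tethered 1,6-diyne: ethynyl ether of the 1-(4-methoxyphenyl)-2-aryl-6-(4-methoxyphenyl)hex-5-en-3-yn-1-ol, C2 and C3 as in the target | C#CO[C@H](c1ccc(OC)cc1)[C@H](C#C/C=C/c1ccc(OC)cc1)c1cc(OC)c2c(c1)[C@@H](c1cc(OC)cc(OC)c1)[C@H](c1ccc(OC)cc1)O2
A3 | alternative 1 | ethoxyacetylene | CCOC#C
A4 | alternative 2 | trans-5-chloro-3-(3,5-dimethoxyphenyl)-7-methoxy-2,3-dihydrobenzofuran-2-carboxylic acid | Clc1cc(OC)c2c(c1)[C@@H](c1cc(OC)cc(OC)c1)[C@H](C(=O)O)O2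
A5 | alternative 2 | trans-3-bromo-6-chloro-4-(3,5-dimethoxyphenyl)-8-methoxy-3,4-dihydrocoumarin | O=C1Oc2c(OC)cc(Cl)cc2[C@@H](c2cc(OC)cc(OC)c2)[C@@H]1Br
A6 | alternative 3 | hexamethyl ether of the target with free C6 hydroxyl | COc1ccc(/C=C/c2cc(O)cc3c2[C@H](c2cc(OC)c4c(c2)[C@@H](c2cc(OC)cc(OC)c2)[C@H](c2ccc(OC)cc2)O4)[C@@H](c2ccc(OC)cc2)O3)cc1
A7 | alternative 3 | open-chain bis-carbinol with three methoxymethyl ethers, C3 and C3' as in the target, both carbinol centres mixed | COc1ccc(/C=C/c2cc(OCOC)cc(OCOC)c2[C@H](c2cc(OC)c(OCOC)c(c2)[C@@H](c2cc(OC)cc(OC)c2)C(O)c2ccc(OC)cc2)C(O)c2ccc(OC)cc2)cc1
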